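**Retrosynthetic overview**
- Last operations: cleave two primary TBS ethers; before that, attach the only ring (the butenolide) intact by B-alkyl Suzuki–Miyaura coupling of the hydroborated allyl arm with 3-bromofuran-2(5H)-one. No ring is formed on the route.
- Acetoxymethyl centre (R): not made by auxiliary alkylation; the C–C bond and the stereocentre are made together by lithiation–borylation (1,2-metallate shift) of a primary TIB ester with the (Z)-homoallyl boronate, then CH2 insertion and oxidation.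
- Hydroxymethyl centre (S): the same tactic one round earlier, from two derivatives of but-3-en-1-ol; (–)-sparteine serves both centres because the roles of linker and side arm are exchanged.
- (Z)-allylic ether: Z-selective Wittig reaction of a boron-bearing ylide with 1-(TBS-oxy)propan-2-one.

Assumption: catalogue compounds ((–)-sparteine, 2,4,6-triisopropylbenzoyl chloride, 2-(3-bromopropyl)pinacolborane, 1-(TBS-oxy)propan-2-one, 3-bromofuran-2(5H)-one) count as commercially available.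

Abbreviations: TIB = 2,4,6-triisopropylbenzoyl; Bpin = 4,4,5,5-tetramethyl-1,3,2-dioxaborolan-2-yl; TBS = tert-butyldimethylsilyl; 9-BBN = 9-borabicyclo[3.3.1]nonane.

**Step 1**
Reactants: 1 but-3-en-1-ol; 2 2,4,6-triisopropylbenzoyl chloride
Product: 3 but-3-en-1-yl 2,4,6-triisopropylbenzoate
Conditions: NaH, THF, 0 °C; then 2, 0 °C to 60 °C
Reagents that add atoms: 2,4,6-triisopropylbenzoyl chloride, CC(C)c1cc(C(C)C)c(C(Cl)=O)c(C(C)C)c1
Why: Acylation of the sodium alkoxide by the hindered acid chloride (esterification) installs the TIB ester that later directs α-lithiation and acts as the leaving group of the 1,2-shift; no stereocentre.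

**Step 2**
Reactants: 3 but-3-en-1-yl 2,4,6-triisopropylbenzoate; 4 pinacolborane
Product: 5 4-(Bpin)butyl 2,4,6-triisopropylbenzoate
Conditions: [IrCl(cod)]2 (cod = C8H12; 1.5 mol %), Ph2PCH2PPh2 (3 mol %), CH2Cl2, rt
Reagents that add atoms: pinacolborane, CC1(C)OBOC1(C)C
Why: Iridium-catalysed anti-Markovnikov hydroboration of the terminal alkene gives the primary pinacol boronate and leaves the hindered ester alone, so one alcohol supplies both coupling partners.

**Step 3**
Reactants: 3 but-3-en-1-yl 2,4,6-triisopropylbenzoate; 5 4-(Bpin)butyl 2,4,6-triisopropylbenzoate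
Product: 8 (S)-5-(Bpin)oct-7-en-1-yl 2,4,6-triisopropylbenzoate, via lithiated benzoate 6 (not isolated), via boronate complex 7 (not isolated)
Conditions: 3 (1.3 equiv), s-BuLi (1.3 equiv), (–)-sparteine (1.3 equiv), Et2O, –78 °C, 5 h; then 5 (1.0 equiv), –78 °C, 1 h; then reflux, 12 h
Reagents that add atoms: boronic ester 5, CC1(C)OB(CCCCOC(=O)c2c(C(C)C)cc(C(C)C)cc2C(C)C)OC1(C)C
Why: Lithiation–borylation: s-BuLi/(–)-sparteine removes the pro-S α-hydrogen of 3, boronate 5 adds with retention and its alkyl group then migrates from boron to carbon with inversion as the TIB carboxylate leaves (1,2-metallate rearrangement), which joins the fragments and sets the S centre at about 97:3 er.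

**Step 4**
Reactants: 8 (S)-5-(Bpin)oct-7-en-1-yl 2,4,6-triisopropylbenzoate; 9 bromochloromethane; 10 hydrogen peroxide
Product: 13 (S)-5-(hydroxymethyl)oct-7-en-1-yl 2,4,6-triisopropylbenzoate, via chloromethyl boronate complex 11 (not isolated), via homologated boronic ester 12 (not isolated)
Conditions: BrCH2Cl, n-BuLi, Et2O, –78 °C to rt; then NaOH, H2O2, THF/H2O, 0 °C to rt
Reagents that add atoms: bromochloromethane, ClCBr; hydrogen peroxide, OO
Why: Matteson one-carbon homologation with ClCH2Li made in the flask (1,2-shift with retention at the migrating stereocentre) followed by oxidation of the primary C–B bond turns CH–B into CH–CH2OH, and only one CH2 is inserted because the ate complex rearranges only on warming, after the excess carbenoid has decomposed.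

**Step 5**
Reactants: 13 (S)-5-(hydroxymethyl)oct-7-en-1-yl 2,4,6-triisopropylbenzoate; 14 tert-butyldimethylsilyl chloride
Product: 15 (S)-5-[(TBS-oxy)methyl]oct-7-en-1-yl 2,4,6-triisopropylbenzoate
Conditions: TBSCl, imidazole, DMF, rt
Reagents that add atoms: tert-butyldimethylsilyl chloride, CC(C)(C)[Si](C)(C)Cl
Why: Standard silylation of the primary alcohol gives an ether that survives s-BuLi and is removed together with the allylic TBS ether in the last step.

**Step 6**
Reactants: 16 2-(3-bromopropyl)-4,4,5,5-tetramethyl-1,3,2-dioxaborolane; 17 triphenylphosphine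
Product: 18 triphenyl[3-(Bpin)propyl]phosphonium bromide
Conditions: MeCN, reflux, 48 h
Reagents that add atoms: triphenylphosphine, c1ccc(cc1)P(c1ccccc1)c1ccccc1
Why: SN2 quaternisation of the phosphine by the primary bromide gives the Wittig salt while the pinacol boronate stays intact.

**Step 7**
Reactants: 18 triphenyl[3-(Bpin)propyl]phosphonium bromide; 19 1-(TBS-oxy)propan-2-one
Product: 21 (Z)-tert-butyldimethyl{[2-methyl-5-(Bpin)pent-2-en-1-yl]oxy}silane, via phosphonium ylide 20 (not isolated)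
Conditions: NaN(SiMe3)2, THF, –78 °C to 0 °C; then 19, –78 °C to rt
Reagents that add atoms: 1-(TBS-oxy)propan-2-one, CC(=O)CO[Si](C)(C)C(C)(C)C
Why: Wittig olefination of an α-silyloxy ketone by a salt-free non-stabilised ylide (Still's Z-selective variant) places CH2OTBS cis to the chain and so gives the (Z)-trisubstituted alkene directly at the allylic-alcohol oxidation level; the alkyl pinacol boronate is expected to tolerate the hindered amide base and the ylide.

**Step 8**
Reactants: 15 (S)-5-[(TBS-oxy)methyl]oct-7-en-1-yl 2,4,6-triisopropylbenzoate; 21 (Z)-tert-butyldimethyl{[2-methyl-5-(Bpin)pent-2-en-1-yl]oxy}silane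
Product: 24 (4S,8R,11Z)-13-(TBS-oxy)-4-[(TBS-oxy)methyl]-12-methyl-8-(Bpin)trideca-1,11-diene, via lithiated benzoate 22 (not isolated), via boronate complex 23 (not isolated)
Conditions: 15 (1.0 equiv), s-BuLi (1.2 equiv), (–)-sparteine (1.2 equiv), Et2O, –78 °C, 5 h; then 21 (1.5 equiv), –78 °C, 1 h; then reflux, 12 h
Reagents that add atoms: boronic ester 21, CC1(C)OB(CC/C=C(/C)CO[Si](C)(C)C(C)(C)C)OC1(C)C
Why: Second lithiation–borylation: (–)-sparteine again removes the pro-S hydrogen next to the TIB ester and, because here the linker carries the carbenoid carbon and the side arm migrates from boron (the reverse of step 3), the same ligand delivers the R centre by retention then inversion, independently of the remote S centre.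

**Step 9**
Reactants: 24 (4S,8R,11Z)-13-(TBS-oxy)-4-[(TBS-oxy)methyl]-12-methyl-8-(Bpin)trideca-1,11-diene; 9 bromochloromethane; 10 hydrogen peroxide
Product: 27 (2R,6S)-6-[(TBS-oxy)methyl]-2-[(3Z)-5-(TBS-oxy)-4-methylpent-3-en-1-yl]non-8-en-1-ol, via chloromethyl boronate complex 25 (not isolated), via homologated boronic ester 26 (not isolated)
Conditions: BrCH2Cl, n-BuLi, Et2O, –78 °C to rt; then NaOH, H2O2, THF/H2O, 0 °C to rt
Reagents that add atoms: bromochloromethane, ClCBr; hydrogen peroxide, OO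
Why: Matteson homologation then oxidation as in step 4 inserts CH2 with retention and converts the C–B bond into the primary alcohol at the R centre, which is now the only free hydroxyl.

**Step 10**
Reactants: 27 (2R,6S)-6-[(TBS-oxy)methyl]-2-[(3Z)-5-(TBS-oxy)-4-methylpent-3-en-1-yl]non-8-en-1-ol; 28 acetic anhydride
Product: 29 (2R,6S)-6-[(TBS-oxy)methyl]-2-[(3Z)-5-(TBS-oxy)-4-methylpent-3-en-1-yl]non-8-en-1-yl acetate
Conditions: Ac2O, pyridine, DMAP (cat.), CH2Cl2, 0 °C to rt
Reagents that add atoms: acetic anhydride, CC(=O)OC(C)=O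
Why: DMAP-catalysed acylation of the single free hydroxyl fixes the acetate on the correct hydroxymethyl group while the other two oxygens are silylated.

**Step 11**
Reactants: 29 (2R,6S)-6-[(TBS-oxy)methyl]-2-[(3Z)-5-(TBS-oxy)-4-methylpent-3-en-1-yl]non-8-en-1-yl acetate; 30 3-bromofuran-2(5H)-one
Product: 32 (2R,6S)-6-[(TBS-oxy)methyl]-2-[(3Z)-5-(TBS-oxy)-4-methylpent-3-en-1-yl]-9-(2-oxo-2,5-dihydrofuran-3-yl)nonyl acetate, via B-alkyl-9-BBN adduct 31 (not isolated)
Conditions: 9-BBN (1.5 equiv), THF, 0 °C to rt; then 30 (1.5 equiv), PdCl2(dppf) [dppf = Fe(C5H4PPh2)2] (10 mol %), AsPh3 (10 mol %), K3PO4 (3 M aq), DMF, rt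
Reagents that add atoms: 3-bromofuran-2(5H)-one, O=C1OCC=C1Br
Why: 9-BBN hydroborates only the monosubstituted alkene (trisubstituted alkene and acetate untouched at rt), and B-alkyl Suzuki–Miyaura coupling with the α-bromobutenolide under mild aqueous phosphate then attaches the intact ring in one operation.

**Step 12**
Reactants: 32 (2R,6S)-6-[(TBS-oxy)methyl]-2-[(3Z)-5-(TBS-oxy)-4-methylpent-3-en-1-yl]-9-(2-oxo-2,5-dihydrofuran-3-yl)nonyl acetate
Product: 33 (2R,6S)-6-(hydroxymethyl)-2-[(3Z)-5-hydroxy-4-methylpent-3-en-1-yl]-9-(2-oxo-2,5-dihydrofuran-3-yl)nonyl acetate (target)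
Conditions: HF·pyridine, pyridine, THF, 0 °C to rt
Reagents that add atoms: none
Why: Buffered fluoride desilylation cleaves both primary TBS ethers without hydrolysing or shifting the acetate or opening the butenolide, and the product SMILES is identical to the target.

**Compound list**
1 | but-3-en-1-ol | C=CCCO | starting material
2 | 2,4,6-triisopropylbenzoyl chloride | CC(C)c1cc(C(C)C)c(C(Cl)=O)c(C(C)C)c1 | starting material
3 | but-3-en-1-yl 2,4,6-triisopropylbenzoate | C=CCCOC(=O)c1c(C(C)C)cc(C(C)C)cc1C(C)C | intermediate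
4 | pinacolborane | CC1(C)OBOC1(C)C | starting material
5 | 4-(Bpin)butyl 2,4,6-triisopropylbenzoate | CC1(C)OB(CCCCOC(=O)c2c(C(C)C)cc(C(C)C)cc2C(C)C)OC1(C)C | intermediate
6 | (S)-1-lithiobut-3-en-1-yl 2,4,6-triisopropylbenzoate as its (–)-sparteine complex (ligand not drawn) | C=CC[C@H]([Li])OC(=O)c1c(C(C)C)cc(C(C)C)cc1C(C)C | intermediate
7 | lithium [(S)-1-(TIB-oxy)but-3-en-1-yl][4-(TIB-oxy)butyl](pinacolato)borate | C=CC[C@@H](OC(=O)c1c(C(C)C)cc(C(C)C)cc1C(C)C)[B-]1(CCCCOC(=O)c2c(C(C)C)cc(C(C)C)cc2C(C)C)OC(C)(C)C(C)(C)O1.[Li+] | intermediate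
8 | (S)-5-(Bpin)oct-7-en-1-yl 2,4,6-triisopropylbenzoate | C=CC[C@@H](B1OC(C)(C)C(C)(C)O1)CCCCOC(=O)c1c(C(C)C)cc(C(C)C)cc1C(C)C | intermediate
9 | bromochloromethane | ClCBr | starting material
10 | hydrogen peroxide | OO | starting material
11 | lithium (chloromethyl)(pinacolato)borate complex of 8 (configuration as in 8) | C=CC[C@@H]([B-]1(CCl)OC(C)(C)C(C)(C)O1)CCCCOC(=O)c1c(C(C)C)cc(C(C)C)cc1C(C)C.[Li+] | intermediate
12 | (S)-5-[(Bpin)methyl]oct-7-en-1-yl 2,4,6-triisopropylbenzoate | C=CC[C@@H](CB1OC(C)(C)C(C)(C)O1)CCCCOC(=O)c1c(C(C)C)cc(C(C)C)cc1C(C)C | intermediate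
13 | (S)-5-(hydroxymethyl)oct-7-en-1-yl 2,4,6-triisopropylbenzoate | C=CC[C@@H](CO)CCCCOC(=O)c1c(C(C)C)cc(C(C)C)cc1C(C)C | intermediate
14 | tert-butyldimethylsilyl chloride | CC(C)(C)[Si](C)(C)Cl | starting material
15 | (S)-5-[(TBS-oxy)methyl]oct-7-en-1-yl 2,4,6-triisopropylbenzoate | C=CC[C@@H](CO[Si](C)(C)C(C)(C)C)CCCCOC(=O)c1c(C(C)C)cc(C(C)C)cc1C(C)C | intermediate
16 | 2-(3-bromopropyl)-4,4,5,5-tetramethyl-1,3,2-dioxaborolane | BrCCCB1OC(C)(C)C(C)(C)O1 | starting material
17 | triphenylphosphine | c1ccc(cc1)P(c1ccccc1)c1ccccc1 | starting material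
18 | triphenyl[3-(Bpin)propyl]phosphonium bromide | CC1(C)OB(CCC[P+](c2ccccc2)(c2ccccc2)c2ccccc2)OC1(C)C.[Br-] | intermediate
19 | 1-(TBS-oxy)propan-2-one | CC(=O)CO[Si](C)(C)C(C)(C)C | starting material
20 | triphenyl[3-(Bpin)propylidene]phosphorane | CC1(C)OB(CCC=P(c2ccccc2)(c2ccccc2)c2ccccc2)OC1(C)C | intermediate
21 | (Z)-tert-butyldimethyl{[2-methyl-5-(Bpin)pent-2-en-1-yl]oxy}silane | CC1(C)OB(CC/C=C(/C)CO[Si](C)(C)C(C)(C)C)OC1(C)C | intermediate
22 | (1S,5S)-1-lithio-5-[(TBS-oxy)methyl]oct-7-en-1-yl 2,4,6-triisopropylbenzoate as its (–)-sparteine complex (ligand not drawn) | [Li][C@H](OC(=O)c1c(C(C)C)cc(C(C)C)cc1C(C)C)CCC[C@H](CO[Si](C)(C)C(C)(C)C)CC=C | intermediate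
23 | lithium boronate complex of 22 with 21 (carbinol carbon S; other centre and alkene unchanged) | CC1(C)O[B-](CC/C=C(/C)CO[Si](C)(C)C(C)(C)C)(OC1(C)C)[C@H](OC(=O)c1c(C(C)C)cc(C(C)C)cc1C(C)C)CCC[C@H](CO[Si](C)(C)C(C)(C)C)CC=C.[Li+] | intermediate
24 | (4S,8R,11Z)-13-(TBS-oxy)-4-[(TBS-oxy)methyl]-12-methyl-8-(Bpin)trideca-1,11-diene | CC1(C)OB(OC1(C)C)[C@@H](CC/C=C(/C)CO[Si](C)(C)C(C)(C)C)CCC[C@H](CO[Si](C)(C)C(C)(C)C)CC=C | intermediate
25 | lithium (chloromethyl)(pinacolato)borate complex of 24 (configuration as in 24) | CC1(C)O[B-](CCl)(OC1(C)C)[C@@H](CC/C=C(/C)CO[Si](C)(C)C(C)(C)C)CCC[C@H](CO[Si](C)(C)C(C)(C)C)CC=C.[Li+] | intermediate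
26 | 2-{(2R,6S)-6-[(TBS-oxy)methyl]-2-[(3Z)-5-(TBS-oxy)-4-methylpent-3-en-1-yl]non-8-en-1-yl}-4,4,5,5-tetramethyl-1,3,2-dioxaborolane | CC1(C)OB(C[C@@H](CC/C=C(/C)CO[Si](C)(C)C(C)(C)C)CCC[C@H](CO[Si](C)(C)C(C)(C)C)CC=C)OC1(C)C | intermediate
27 | (2R,6S)-6-[(TBS-oxy)methyl]-2-[(3Z)-5-(TBS-oxy)-4-methylpent-3-en-1-yl]non-8-en-1-ol | OC[C@@H](CC/C=C(/C)CO[Si](C)(C)C(C)(C)C)CCC[C@H](CO[Si](C)(C)C(C)(C)C)CC=C | intermediate
28 | acetic anhydride | CC(=O)OC(C)=O | starting material
29 | (2R,6S)-6-[(TBS-oxy)methyl]-2-[(3Z)-5-(TBS-oxy)-4-methylpent-3-en-1-yl]non-8-en-1-yl acetate | CC(=O)OC[C@@H](CC/C=C(/C)CO[Si](C)(C)C(C)(C)C)CCC[C@H](CO[Si](C)(C)C(C)(C)C)CC=C | intermediate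
30 | 3-bromofuran-2(5H)-one | O=C1OCC=C1Br | starting material
31 | B-alkyl-9-BBN adduct of 29 (boron on the former terminal alkene carbon; both centres spatially as in 29) | CC(=O)OC[C@@H](CC/C=C(/C)CO[Si](C)(C)C(C)(C)C)CCC[C@H](CO[Si](C)(C)C(C)(C)C)CCCB1C2CCCC1CCC2 | intermediate
32 | (2R,6S)-6-[(TBS-oxy)methyl]-2-[(3Z)-5-(TBS-oxy)-4-methylpent-3-en-1-yl]-9-(2-oxo-2,5-dihydrofuran-3-yl)nonyl acetate | CC(=O)OC[C@@H](CC/C=C(/C)CO[Si](C)(C)C(C)(C)C)CCC[C@H](CO[Si](C)(C)C(C)(C)C)CCCC1=CCOC1=O | intermediate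
33 | (2R,6S)-6-(hydroxymethyl)-2-[(3Z)-5-hydroxy-4-methylpent-3-en-1-yl]-9-(2-oxo-2,5-dihydrofuran-3-yl)nonyl acetate | CC(=O)OC[C@@H](CC/C=C(/C)CO)CCC[C@H](CO)CCCC1=CCOC1=O | target

**Summary**
Total step count: 12. Longest linear sequence: 10 steps (steps 1, 2, 3, 4, 5, 8, 9, 10, 11, 12, from but-3-en-1-ol). Two reagent-controlled events at about 97:3 each should give the target almost enantiopure but with roughly 5–6% of remote epimers that will be hard to separate.

**The three steps most likely to fail**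

Step 7. The ylide carries a boronate three atoms away, which may complex or consume part of the ylide. Z:E with a silyl ether may also be lower than with acetal-protected hydroxyacetone. The fallback changes the olefination and sets out from 4, returning at 21. Iridium-catalysed hydroboration of 3,3-diethoxyprop-1-ene with 4 (conditions of step 2) gives 2-(3,3-diethoxypropyl)-4,4,5,5-tetramethyl-1,3,2-dioxaborolane F1. Dilute aqueous HCl in acetone gives 3-(Bpin)propanal F2. Still–Gennari olefination with methyl 2-[bis(2,2,2-trifluoroethoxy)phosphoryl]propanoate (KN(SiMe3)2, 18-crown-6, THF, –78 °C) gives methyl (Z)-2-methyl-5-(Bpin)pent-2-enoate F3. Reduction with i-Bu2AlH (CH2Cl2, –78 °C) gives (Z)-2-methyl-5-(Bpin)pent-2-en-1-ol F4, and silylation with 14 and imidazole gives 21. Here the Z geometry comes from a stabilised phosphonate anion that does not interact with boron.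

Step 8. Deprotonation of 15 in the coupling flask may be incomplete or less selective than for 3, and any shortfall wastes boronate 21 and lowers the dr. The fallback changes how the carbenoid is made and sets out from 15, returning at 24. The same deprotonation (s-BuLi, (–)-sparteine, Et2O, –78 °C) is quenched with Me3SnCl to give (1S,5S)-5-[(TBS-oxy)methyl]-1-(trimethylstannyl)oct-7-en-1-yl 2,4,6-triisopropylbenzoate F5. F5 is isolable, so its diastereomeric purity can be measured and it can be purified. Tin–lithium exchange (n-BuLi, Et2O, –78 °C, retention) then regenerates 22 quantitatively without sparteine, and one equivalent of 21 carries it through 23 to 24. This fallback does not help if 15 cannot be lithiated at all.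

Step 11. Oxidative addition to the α-bromo lactone may be slow relative to protodeboronation, and the bromobutenolide, the product and the acetate are all base-sensitive. The fallback avoids palladium, sets out from 29 and returns at 32. Hydroboration to 31 as before, then oxidation with NaBO3·4H2O, gives (2R,6S)-9-hydroxy-6-[(TBS-oxy)methyl]-2-[(3Z)-5-(TBS-oxy)-4-methylpent-3-en-1-yl]nonyl acetate F6. I2, PPh3 and imidazole give the corresponding 9-iodononyl acetate F7. Alkylation of the lithium enolate of 3-(phenylsulfanyl)oxolan-2-one (LiN(SiMe3)2, THF/DMPU, –78 to 0 °C) gives the 9-[2-oxo-3-(phenylsulfanyl)oxolan-3-yl]nonyl acetate F8. One equivalent of mCPBA (CH2Cl2, –78 °C) gives the 9-[2-oxo-3-(phenylsulfinyl)oxolan-3-yl]nonyl acetate F9, and thermal syn-elimination (toluene, 110 °C, CaCO3) gives the endocyclic butenolide 32.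

**Further compounds**
F1 | step 7 | 2-(3,3-diethoxypropyl)-4,4,5,5-tetramethyl-1,3,2-dioxaborolane | CCOC(CCB1OC(C)(C)C(C)(C)O1)OCC
F2 | step 7 | 3-(Bpin)propanal | O=CCCB1OC(C)(C)C(C)(C)O1
F3 | step 7 | methyl (Z)-2-methyl-5-(Bpin)pent-2-enoate | COC(=O)/C(C)=C\CCB1OC(C)(C)C(C)(C)O1
F4 | step 7 | (Z)-2-methyl-5-(Bpin)pent-2-en-1-ol | OC/C(C)=C\CCB1OC(C)(C)C(C)(C)O1
F5 | step 8 | (1S,5S)-5-[(TBS-oxy)methyl]-1-(trimethylstannyl)oct-7-en-1-yl 2,4,6-triisopropylbenzoate | C[Sn](C)(C)[C@H](OC(=O)c1c(C(C)C)cc(C(C)C)cc1C(C)C)CCC[C@H](CO[Si](C)(C)C(C)(C)C)CC=C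
F6 | step 11 | (2R,6S)-9-hydroxy-6-[(TBS-oxy)methyl]-2-[(3Z)-5-(TBS-oxy)-4-methylpent-3-en-1-yl]nonyl acetate | CC(=O)OC[C@@H](CC/C=C(/C)CO[Si](C)(C)C(C)(C)C)CCC[C@H](CO[Si](C)(C)C(C)(C)C)CCCO
F7 | step 11 | (2R,6S)-9-iodo-6-[(TBS-oxy)methyl]-2-[(3Z)-5-(TBS-oxy)-4-methylpent-3-en-1-yl]nonyl acetate | CC(=O)OC[C@@H](CC/C=C(/C)CO[Si](C)(C)C(C)(C)C)CCC[C@H](CO[Si](C)(C)C(C)(C)C)CCCI
F8 | step 11 | (2R,6S)-6-[(TBS-oxy)methyl]-2-[(3Z)-5-(TBS-oxy)-4-methylpent-3-en-1-yl]-9-[2-oxo-3-(phenylsulfanyl)oxolan-3-yl]nonyl acetate (lactone centre as a mixture) | CC(=O)OC[C@@H](CC/C=C(/C)CO[Si](C)(C)C(C)(C)C)CCC[C@H](CO[Si](C)(C)C(C)(C)C)CCCC1(Sc2ccccc2)CCOC1=O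
F9 | step 11 | (2R,6S)-6-[(TBS-oxy)methyl]-2-[(3Z)-5-(TBS-oxy)-4-methylpent-3-en-1-yl]-9-[2-oxo-3-(phenylsulfinyl)oxolan-3-yl]nonyl acetate (lactone and sulfur centres as a mixture) | CC(=O)OC[C@@H](CC/C=C(/C)CO[Si](C)(C)C(C)(C)C)CCC[C@H](CO[Si](C)(C)C(C)(C)C)CCCC1(S(=O)c2ccccc2)CCOC1=O
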